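**Early rates.** At early times I look at one number per flask: how fast target appears up to the first reading. Starting material turns to target under catalyst in closed, stirred flasks.

| flask | starting material | catalyst | time |
|---|---|---|---|
| Friday's | 1.00 M | 0.100 M |  |
| Saturday's | 1.00 M | 0.0500 M |  |
| Wednesday's | 2.00 M | 0.100 M |  |
| Thursday's | 0.330 M | 0.0330 M | 23 h |

| Friday's run: time / h | Friday's run: [target] / M | Saturday's run: time / h | Saturday's run: [target] / M | Wednesday's run: time / h | Wednesday's run: [target] / M |
|---|---|---|---|---|---|
| 3.8 | 0.217 | 3.8 | 0.060 | 3.8 | 0.309 |
| 7.7 | 0.436 | 7.7 | 0.130 | 7.7 | 0.789 |
| 12 | 0.611 | 12 | 0.229 | 12 | 1.246 |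
| 15 | 0.685 | 15 | 0.298 | 15 | 1.415 |
| 19 | 0.741 | 19 | 0.373 | 19 | 1.524 |
| 23 | 0.771 | 23 | 0.430 | 23 | 1.559 |

(each reading ± 0.003 M)

- Overall: starting material -> target, with catalyst as catalyst.
- Constant volume, constant temperature.
- A reading of a species includes what of it is bound.
- An order is taken over about fifteen percent of the charge, up and down.

- the exponent of [catalyst] in the starting rate at the charge of the Friday's run (at the point where two percent of the starting material have become target)
- the exponent of [starting material] in the starting rate at the charge of the Friday's run (at the point where two percent of the starting material have become target) (one fixed amount of target, the same in the runs compared)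
- target in the Thursday's run at 23 h, as a share of the starting material charged

**Share rate.** Friday's flask makes target at 0.0571 M h⁻¹ up to its first reading. Dividing by the charge gives the share rate f, the share of the starting material turned per hour: 0.0571 h⁻¹ for Friday's flask.

**Two slowings.** Halving the catalyst from Friday's to Saturday's flask cuts the first reading by a factor that gives an order in catalyst, n, of 1.85. Doubling the starting material from Friday's to Wednesday's flask gives an order in starting material, m, of 0.510, which is less than first order. That m belongs to the range above Friday's charge. Thursday's flask lies below it, and I expect the order to climb towards one there. So I take the mean of the reading and one, 0.755, a judgement of mine.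

For Thursday's flask, less catalyst multiplies Friday's rate by 0.128, and less starting material multiplies it by 0.433. My estimate of the rate is 0.003164 M h⁻¹, and of f 0.009587 h⁻¹.

**Accumulated slowing.** I let the rate fall with what remains, a pseudo-first-order run-down. At 23 h that gives 19.8% of the charge.

**The forecast.** It gives 1.7 (1.4 to 2) for catalyst, 0.45 (0.1 to 0.8) for starting material, and 26% (19% to 34%) for Thursday's flask, where “slight acceleration takes it” to that value. My figure is lower.

**The result.** Thursday's flask gives 19.7% of the starting material charged at 23 h. At Friday's charge, where two percent of the starting material have become target, the orders are 1.9 in catalyst and 0.40 in starting material.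

    catalyst + starting material ⇌ catalyst-substrate complex, settled at all times (0.5070 M⁻¹)
    catalyst-substrate complex + catalyst → target + 2 catalyst (22.79 M⁻¹ h⁻¹)
    starting material → decomposed substrate (0.02923 h⁻¹)
    starting material + target → 2 target (0.1145 M⁻¹ h⁻¹)

Through the same run-down, Thursday's result means f = 0.009539 h⁻¹, against my 0.00959 h⁻¹. For Saturday's flask, f from its own first reading is 0.0158 h⁻¹, which through the same run-down puts a quarter of the charge at 18.2 h, and Saturday's flask comes to that share at 13.1 h.

The numbers in the tables are simulated from invented constants; scatter was added.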